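The oxane ring is numbered O1, C2 (bearing the acrylic acid), C3, C4, C5 (bearing the chain C1'–C12') and C6. It is cut at C3=C4 and the chain at C2'–C3'. C5 carries C4 in the ring and C1'–C2' outside it, and both can begin as vinyl groups, so a divinyl C5 is prochiral. One ring-closing metathesis joins the C3 vinyl group to one of the two C5 vinyl groups: it closes the dihydropyran, creates C5 trans to C2 and leaves the other vinyl group as the anchor for the trienyl chain. The precursor is the (S)-configured allylic ether of 2-vinylbut-3-en-1-ol with a bulky silyloxymethyl arm on C2, later turned into the acrylic acid.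

Key step: step 5

Assumption: the (R,R)-ligand of step 3 (and the (S,S,S)-phosphoramidite held in reserve) is taken to give the (S)-ether; if the sense proves opposite, the mirror-image ligand is used and nothing else changes.

Step 1
Reactants: 1 penta-1,4-dien-3-ol
Product: 2 (3E)-5-bromopenta-1,3-diene
Conditions: 48% aq. HBr, 0 °C
Reagents that add atoms: hydrogen bromide, Br
Why: Ionisation of the protonated alcohol gives the symmetrical pentadienyl cation, which bromide captures at a terminus to give the conjugated (E)-bromide (allylic transposition, SN1-type substitution).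

Step 2
Reactants: 2 (3E)-5-bromopenta-1,3-diene
Product: 4 2-ethenylbut-3-en-1-ol, via pentadienylindium dibromide 3 (not isolated)
Conditions: In powder, 37% aq. HCHO, THF/H2O, rt
Reagents that add atoms: formaldehyde, C=O
Why: Barbier-type indium allylation in which the pentadienylindium species adds to formaldehyde through a six-membered transition state at its central (γ) carbon, which gives the skipped diene and creates no stereocentre.

Step 3
Reactants: 4 2-ethenylbut-3-en-1-ol; 5 2-ethenyloxirane (racemic)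
Product: 6 (2S)-2-[(2-ethenylbut-3-en-1-yl)oxy]but-3-en-1-ol
Conditions: Pd2(dba)3·CHCl3 (1 mol%), (R,R)-DACH-phenyl Trost ligand (3 mol%), Et3B (1 mol%), CH2Cl2, rt
Reagents that add atoms: none
Why: Dynamic kinetic asymmetric allylic etherification (Tsuji–Trost type) in which zerovalent palladium opens racemic 5 to rapidly interconverting π-allyl complexes, the borane co-catalyst ties alcohol 4 to the alkoxide and delivers it to the internal allyl carbon, and the chiral ligand sets the new stereocentre as S.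

Step 4
Reactants: 6 (2S)-2-[(2-ethenylbut-3-en-1-yl)oxy]but-3-en-1-ol
Product: 7 tert-butyl({(2S)-2-[(2-ethenylbut-3-en-1-yl)oxy]but-3-en-1-yl}oxy)diphenylsilane
Conditions: TBDPSCl, imidazole, CH2Cl2, 0 °C to rt
Reagents that add atoms: tert-butyl(chloro)diphenylsilane, CC(C)(C)[Si](Cl)(c1ccccc1)c1ccccc1
Why: Imidazole-assisted silylation of the primary alcohol (substitution at silicon) installs the bulky, non-coordinating group that is to steer the ring closure, and the stereocentre is not involved.

Step 5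
Reactants: 7 tert-butyl({(2S)-2-[(2-ethenylbut-3-en-1-yl)oxy]but-3-en-1-yl}oxy)diphenylsilane
Product: 8 tert-butyl{[(2S,5R)-5-ethenyl-5,6-dihydro-2H-pyran-2-yl]methoxy}diphenylsilane
Conditions: second-generation Grubbs catalyst RuCl2(=CHPh)(PCy3)(H2IMes) (5 mol%), 1,4-benzoquinone (10 mol%), CH2Cl2 (5 mM), 40 °C
Reagents that add atoms: none
Why: The ruthenium alkylidene loads on a terminal alkene of 7, undergoes [2+2] cycloaddition with the partner vinyl group to a ruthenacyclobutane and cycloreverts with loss of ethene, which forms C3=C4. The closest known reaction type is the diastereotopic-group-selective ring-closing metathesis of trienes that carry a divinyl carbon, as used for dihydropyrans. The one ring closes as a six-membered 5,6-dihydro-2H-pyran by joining the C3 vinyl carbon to the inner carbon of one C5 vinyl group, and no other ring size competes because the two C5 vinyl groups could only close to a cyclopropene. The new stereocentre C5 is controlled by C2: in the half-chair-like closing ring the bulky CH2OTBDPS group sits pseudo-equatorial and the vinyl group that is left over prefers the pseudo-equatorial site as well, which is the 2,5-trans (5R) product. The selectivity needed is the one between the two diastereotopic vinyl groups, secured by this conformational bias and helped by the reversibility of the closure in the presence of the ethene released, which allows the cis isomer to reopen. 1,4-Benzoquinone intercepts ruthenium hydrides so that the doubly allylic C5–H and the allylic C2–H are not isomerised, and high dilution holds back cross-metathesis of the vinyl groups.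

Step 6
Reactants: 8 tert-butyl{[(2S,5R)-5-ethenyl-5,6-dihydro-2H-pyran-2-yl]methoxy}diphenylsilane
Product: 10 2-((3R,6S)-6-{[tert-butyl(diphenyl)silyl]oxymethyl}-3,6-dihydro-2H-pyran-3-yl)ethan-1-ol, via B-alkyl-9-BBN adduct 9 (not isolated)
Conditions: 9-BBN, THF, 0 °C to rt; then NaOH aq., H2O2, 0 °C to rt
Reagents that add atoms: hydrogen peroxide, OO
Why: Hydroboration–oxidation in which 9-BBN adds anti-Markovnikov to the monosubstituted vinyl group far faster than to the cyclic disubstituted alkene and oxidation replaces boron by OH, with neither stereocentre touched.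

Step 7
Reactants: 10 2-((3R,6S)-6-{[tert-butyl(diphenyl)silyl]oxymethyl}-3,6-dihydro-2H-pyran-3-yl)ethan-1-ol
Product: 11 2-((3S,6S)-6-{[tert-butyl(diphenyl)silyl]oxymethyl}oxan-3-yl)ethan-1-ol
Conditions: TsNHNH2, NaOAc, DME/H2O, 85 °C
Reagents that add atoms: none
Why: Diimide reduction in which HN=NH made in the flask transfers both hydrogens to the ring alkene in a concerted syn manner, so that no metal hydride can move the double bond towards C5 or cleave the allylic C–O bond and both stereocentres keep their spatial arrangement.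

Step 8
Reactants: 11 2-((3S,6S)-6-{[tert-butyl(diphenyl)silyl]oxymethyl}oxan-3-yl)ethan-1-ol
Product: 12 tert-butyl{[(2S,5S)-5-(2-iodoethyl)oxan-2-yl]methoxy}diphenylsilane
Conditions: I2, PPh3, imidazole, CH2Cl2, 0 °C to rt
Reagents that add atoms: iodine, II
Why: Appel-type iodination in which the alkoxyphosphonium ion is displaced by iodide in an SN2 reaction at the primary carbon, remote from both stereocentres.

Step 9
Reactants: 13 (2E)-1-bromo-3,7-dimethylocta-2,6-diene (geranyl bromide); 14 trimethyl(prop-1-yn-1-yl)silane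
Product: 17 (5E)-6,10-dimethylundeca-5,9-dien-1-yne, via lithiated silylpropyne 15 (not isolated), via silylated enyne 16 (not isolated)
Conditions: 14, n-BuLi, THF, −78 °C; 13, −78 to 0 °C; then K2CO3, MeOH, rt
Reagents that add atoms: none
Why: Propargylic lithiation of the silylpropyne and SN2 alkylation at the primary carbon of the allylic bromide keep the (E)-alkene, and base-catalysed methanolysis then removes the alkynyl silyl group.

Step 10
Reactants: 17 (5E)-6,10-dimethylundeca-5,9-dien-1-yne
Product: 19 (1E,5E)-1-iodo-2,6,10-trimethylundeca-1,5,9-triene, via alkenyldimethylalane 18 (not isolated)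
Conditions: AlMe3, Cp2ZrCl2 (25 mol%), CH2Cl2, 0 °C to rt; then I2, THF, −30 to 0 °C
Reagents that add atoms: trimethylaluminium, C[Al](C)C; iodine, II
Why: Negishi zirconium-catalysed carboalumination adds Me–Al syn across the terminal alkyne with methyl on the internal carbon, and iodinolysis of the C–Al bond with retention gives the (E)-alkenyl iodide while the trisubstituted alkenes stay inert.

Step 11
Reactants: 12 tert-butyl{[(2S,5S)-5-(2-iodoethyl)oxan-2-yl]methoxy}diphenylsilane; 19 (1E,5E)-1-iodo-2,6,10-trimethylundeca-1,5,9-triene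
Product: 21 tert-butyl{[(2S,5R)-5-[(3E,7E)-4,8,12-trimethyltrideca-3,7,11-trien-1-yl]oxan-2-yl]methoxy}diphenylsilane, via alkylzinc iodide 20 (not isolated)
Conditions: Zn dust (activated with BrCH2CH2Br and Me3SiCl), THF, 40 °C; then 19, Pd(PPh3)4 (5 mol%), THF, rt
Reagents that add atoms: none
Why: Negishi coupling in which zinc inserts into the primary C–I bond and zerovalent palladium joins the alkylzinc to the alkenyl iodide (sp3–sp2) with retention of the (E)-geometry, forming C2'–C3'.

Step 12
Reactants: 21 tert-butyl{[(2S,5R)-5-[(3E,7E)-4,8,12-trimethyltrideca-3,7,11-trien-1-yl]oxan-2-yl]methoxy}diphenylsilane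
Product: 22 {(2S,5R)-5-[(3E,7E)-4,8,12-trimethyltrideca-3,7,11-trien-1-yl]oxan-2-yl}methanol
Conditions: TBAF, THF, 0 °C to rt
Reagents that add atoms: none
Why: Fluoride-driven cleavage of the Si–O bond (desilylation) frees the primary alcohol without touching the trisubstituted alkenes or the stereocentres.

Step 13
Reactants: 22 {(2S,5R)-5-[(3E,7E)-4,8,12-trimethyltrideca-3,7,11-trien-1-yl]oxan-2-yl}methanol
Product: 23 (2S,5R)-5-[(3E,7E)-4,8,12-trimethyltrideca-3,7,11-trien-1-yl]oxane-2-carbaldehyde
Conditions: TEMPO (10 mol%), PhI(OAc)2, CH2Cl2, rt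
Reagents that add atoms: none
Why: Oxoammonium-mediated (TEMPO/PhI(OAc)2) oxidation stops at the aldehyde under near-neutral conditions, so the α-alkoxy stereocentre C2 and the chain alkenes are left alone.

Step 14
Reactants: 23 (2S,5R)-5-[(3E,7E)-4,8,12-trimethyltrideca-3,7,11-trien-1-yl]oxane-2-carbaldehyde
Product: 24 (2S,5R)-2-ethynyl-5-[(3E,7E)-4,8,12-trimethyltrideca-3,7,11-trien-1-yl]oxane
Conditions: dimethyl (1-diazo-2-oxopropyl)phosphonate, K2CO3, MeOH, 0 °C to rt
Reagents that add atoms: dimethyl (1-diazo-2-oxopropyl)phosphonate, COP(=O)(OC)C(=[N+]=[N-])C(C)=O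
Why: Seyferth–Gilbert homologation with the Ohira–Bestmann reagent, in which the diazophosphonate anion adds to the aldehyde, loss of phosphate and N2 gives an alkylidene carbene and a 1,2-hydrogen shift gives the terminal alkyne under base mild enough to keep C2 (whose trans-diequatorial arrangement is also the more stable one).

Step 15
Reactants: 24 (2S,5R)-2-ethynyl-5-[(3E,7E)-4,8,12-trimethyltrideca-3,7,11-trien-1-yl]oxane
Product: 25 2-{(2S,5R)-5-[(3E,7E)-4,8,12-trimethyltrideca-3,7,11-trien-1-yl]oxan-2-yl}prop-2-enoic acid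
Conditions: Pd(OAc)2 (2 mol%), 2-(diphenylphosphino)pyridine (20 mol%), CH3SO3H (20 mol%), CO (20 bar), H2O (10 equiv), acetone, 50 °C
Reagents that add atoms: carbon monoxide, [C-]#[O+]; water, O
Why: Palladium-catalysed Markovnikov hydroxycarbonylation in which a Pd–H species adds across the terminal alkyne with palladium on the internal carbon, CO inserts and water cleaves the acyl–palladium bond to the 2-substituted acrylic acid, while the hindered trisubstituted chain alkenes do not insert and the acid is buffered by the pyridylphosphine.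

Compound list

1 | penta-1,4-dien-3-ol | C=CC(O)C=C | starting material
2 | (3E)-5-bromopenta-1,3-diene | C=C/C=C/CBr | intermediate
3 | (2E)-penta-2,4-dien-1-ylindium dibromide (drawn as the RInBr2 component of the organoindium bromide formed in the flask) | C=C/C=C/C[In](Br)Br | intermediate
4 | 2-ethenylbut-3-en-1-ol | OCC(C=C)C=C | intermediate
5 | 2-ethenyloxirane (racemic) | C=CC1CO1 | starting material
6 | (2S)-2-[(2-ethenylbut-3-en-1-yl)oxy]but-3-en-1-ol | OC[C@@H](OCC(C=C)C=C)C=C | intermediate
7 | tert-butyl({(2S)-2-[(2-ethenylbut-3-en-1-yl)oxy]but-3-en-1-yl}oxy)diphenylsilane | CC(C)(C)[Si](c1ccccc1)(c1ccccc1)OC[C@@H](OCC(C=C)C=C)C=C | intermediate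
8 | tert-butyl{[(2S,5R)-5-ethenyl-5,6-dihydro-2H-pyran-2-yl]methoxy}diphenylsilane | CC(C)(C)[Si](c1ccccc1)(c1ccccc1)OC[C@@H]1C=C[C@@H](C=C)CO1 | intermediate
9 | 9-[2-((3R,6S)-6-{[tert-butyl(diphenyl)silyl]oxymethyl}-3,6-dihydro-2H-pyran-3-yl)ethyl]-9-borabicyclo[3.3.1]nonane | CC(C)(C)[Si](c1ccccc1)(c1ccccc1)OC[C@@H]1C=C[C@@H](CCB2C3CCCC2CCC3)CO1 | intermediate
10 | 2-((3R,6S)-6-{[tert-butyl(diphenyl)silyl]oxymethyl}-3,6-dihydro-2H-pyran-3-yl)ethan-1-ol | CC(C)(C)[Si](c1ccccc1)(c1ccccc1)OC[C@@H]1C=C[C@@H](CCO)CO1 | intermediate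
11 | 2-((3S,6S)-6-{[tert-butyl(diphenyl)silyl]oxymethyl}oxan-3-yl)ethan-1-ol (same spatial arrangement as 10; the 3S label only reflects changed CIP ranking) | CC(C)(C)[Si](c1ccccc1)(c1ccccc1)OC[C@@H]1CC[C@@H](CCO)CO1 | intermediate
12 | tert-butyl{[(2S,5S)-5-(2-iodoethyl)oxan-2-yl]methoxy}diphenylsilane | CC(C)(C)[Si](c1ccccc1)(c1ccccc1)OC[C@@H]1CC[C@@H](CCI)CO1 | intermediate
13 | (2E)-1-bromo-3,7-dimethylocta-2,6-diene (geranyl bromide) | BrC/C=C(\C)CCC=C(C)C | starting material
14 | trimethyl(prop-1-yn-1-yl)silane | CC#C[Si](C)(C)C | starting material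
15 | [3-(trimethylsilyl)prop-2-yn-1-yl]lithium | [Li]CC#C[Si](C)(C)C | intermediate
16 | [(5E)-6,10-dimethylundeca-5,9-dien-1-yn-1-yl]trimethylsilane | C[Si](C)(C)C#CCC/C=C(\C)CCC=C(C)C | intermediate
17 | (5E)-6,10-dimethylundeca-5,9-dien-1-yne | C#CCC/C=C(\C)CCC=C(C)C | intermediate
18 | dimethyl[(1E,5E)-2,6,10-trimethylundeca-1,5,9-trien-1-yl]alane | C[Al](C)/C=C(\C)CC/C=C(\C)CCC=C(C)C | intermediate
19 | (1E,5E)-1-iodo-2,6,10-trimethylundeca-1,5,9-triene | I/C=C(\C)CC/C=C(\C)CCC=C(C)C | intermediate
20 | [2-((3S,6S)-6-{[tert-butyl(diphenyl)silyl]oxymethyl}oxan-3-yl)ethyl]zinc iodide | CC(C)(C)[Si](c1ccccc1)(c1ccccc1)OC[C@@H]1CC[C@@H](CC[Zn]I)CO1 | intermediate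
21 | tert-butyl{[(2S,5R)-5-[(3E,7E)-4,8,12-trimethyltrideca-3,7,11-trien-1-yl]oxan-2-yl]methoxy}diphenylsilane | CC(C)(C)[Si](c1ccccc1)(c1ccccc1)OC[C@@H]1CC[C@@H](CC/C=C(\C)CC/C=C(\C)CCC=C(C)C)CO1 | intermediate
22 | {(2S,5R)-5-[(3E,7E)-4,8,12-trimethyltrideca-3,7,11-trien-1-yl]oxan-2-yl}methanol | OC[C@@H]1CC[C@@H](CC/C=C(\C)CC/C=C(\C)CCC=C(C)C)CO1 | intermediate
23 | (2S,5R)-5-[(3E,7E)-4,8,12-trimethyltrideca-3,7,11-trien-1-yl]oxane-2-carbaldehyde | O=C[C@@H]1CC[C@@H](CC/C=C(\C)CC/C=C(\C)CCC=C(C)C)CO1 | intermediate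
24 | (2S,5R)-2-ethynyl-5-[(3E,7E)-4,8,12-trimethyltrideca-3,7,11-trien-1-yl]oxane | C#C[C@@H]1CC[C@@H](CC/C=C(\C)CC/C=C(\C)CCC=C(C)C)CO1 | intermediate
25 | 2-{(2S,5R)-5-[(3E,7E)-4,8,12-trimethyltrideca-3,7,11-trien-1-yl]oxan-2-yl}prop-2-enoic acid | C=C(C(=O)O)[C@@H]1CC[C@@H](CC/C=C(\C)CC/C=C(\C)CCC=C(C)C)CO1 | target

Total step count: 15. Longest linear sequence: 13 steps (steps 1–8 and 11–15, from penta-1,4-dien-3-ol); steps 9 and 10 build the alkenyl iodide in a separate branch.

Steps most likely to fail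

Step 5. The ring closure may discriminate poorly between the two diastereotopic vinyl groups, which would leave a C5-epimeric mixture that no later step can correct; ruthenium-hydride migration of the doubly allylic C5–H is the second hazard. The reserve sets C5 by auxiliary control before the ring is closed, so that the metathesis has only one vinyl group to use. It sets out from 5 and rejoins the route at 10. (4R)-4-Benzyl-1,3-oxazolidin-2-one is N-acylated with but-3-enoic acid (pivaloyl chloride, Et3N, LiCl, THF) to (4R)-4-benzyl-3-(but-3-enoyl)-1,3-oxazolidin-2-one F1. Evans alkylation of its sodium enolate (NaHMDS, THF, −78 °C) with tert-butyl bromoacetate, on the face away from the benzyl group, should give tert-butyl (3R)-3-{[(4R)-4-benzyl-2-oxo-1,3-oxazolidin-3-yl]carbonyl}pent-4-enoate F2. LiBH4 (THF, 0 °C) removes the auxiliary reductively and leaves the tert-butyl ester, giving tert-butyl (3R)-3-(hydroxymethyl)pent-4-enoate F3. This alcohol takes the place of 4 under the conditions of step 3 with 5 to give tert-butyl (3R)-3-({[(2S)-1-hydroxybut-3-en-2-yl]oxy}methyl)pent-4-enoate F4. Silylation as in step 4 gives tert-butyl (3R)-3-({[(2S)-1-{[tert-butyl(diphenyl)silyl]oxy}but-3-en-2-yl]oxy}methyl)pent-4-enoate F5. Ring-closing metathesis of this diene with the catalyst of step 5 gives tert-butyl 2-((3R,6S)-6-{[tert-butyl(diphenyl)silyl]oxymethyl}-3,6-dihydro-2H-pyran-3-yl)acetate F6. Reduction of the ester with DIBAL-H (CH2Cl2, −78 to 0 °C) gives 10.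

Step 15. Carbon monoxide may be delivered to the terminal alkyne carbon (linear acid), or the palladium hydride and the acid co-catalyst may isomerise or cyclise the triene chain. The reserve replaces the alkyne hydroxycarbonylation by carbonylation of an enol triflate; it sets out from 23 and rejoins at 25. Addition of MeMgBr (THF, −78 °C) gives 1-{(2S,5R)-5-[(3E,7E)-4,8,12-trimethyltrideca-3,7,11-trien-1-yl]oxan-2-yl}ethan-1-ol F7 as a carbinol mixture. Oxidation with Dess–Martin periodinane (NaHCO3, CH2Cl2) gives 1-{(2S,5R)-5-[(3E,7E)-4,8,12-trimethyltrideca-3,7,11-trien-1-yl]oxan-2-yl}ethan-1-one F8. Kinetic deprotonation at the methyl group (KHMDS, THF, −78 °C) and trapping with PhNTf2 give 1-{(2S,5R)-5-[(3E,7E)-4,8,12-trimethyltrideca-3,7,11-trien-1-yl]oxan-2-yl}ethenyl trifluoromethanesulfonate F9. Palladium-catalysed hydroxycarbonylation of the triflate (Pd(OAc)2, PPh3, KOAc, CO at 1 atm, DMF, rt, then aqueous acid) gives 25 under base-buffered conditions.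

Step 3. The alcohol may attack the terminal allyl carbon (linear ether), or the π-allyl complexes may equilibrate too slowly, which would erode the enantiomeric purity of C2. The reserve moves the stereo-determining event to an iridium-catalysed branched-selective allylic etherification; it sets out from 4 and rejoins at 7, which also makes step 4 unnecessary. But-2-yne-1,4-diol is reduced with LiAlH4 (THF, reflux) to (2E)-but-2-ene-1,4-diol F10. Monosilylation (NaH, TBDPSCl, THF) gives (2E)-4-{[tert-butyl(diphenyl)silyl]oxy}but-2-en-1-ol F11. Boc2O/DMAP converts it into tert-butyl (2E)-4-{[tert-butyl(diphenyl)silyl]oxy}but-2-en-1-yl carbonate F12. Alcohol 4 is turned into its copper alkoxide (n-BuLi, then CuI, THF, 0 °C) and coupled with F12 in the presence of [Ir(cod)Cl]2 and the (S,S,S)-configured binaphthol-derived N,N-bis(1-phenylethyl)phosphoramidite (THF, rt). Attack at the substituted allyl terminus should give 7 directly.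

Further compounds

F1 | step 5 | (4R)-4-benzyl-3-(but-3-enoyl)-1,3-oxazolidin-2-one | C=CCC(=O)N1[C@H](Cc2ccccc2)COC1=O
F2 | step 5 | tert-butyl (3R)-3-{[(4R)-4-benzyl-2-oxo-1,3-oxazolidin-3-yl]carbonyl}pent-4-enoate | C=C[C@@H](CC(=O)OC(C)(C)C)C(=O)N1[C@H](Cc2ccccc2)COC1=O
F3 | step 5 | tert-butyl (3R)-3-(hydroxymethyl)pent-4-enoate | C=C[C@@H](CC(=O)OC(C)(C)C)CO
F4 | step 5 | tert-butyl (3R)-3-({[(2S)-1-hydroxybut-3-en-2-yl]oxy}methyl)pent-4-enoate | C=C[C@@H](CC(=O)OC(C)(C)C)CO[C@H](CO)C=C
F5 | step 5 | tert-butyl (3R)-3-({[(2S)-1-{[tert-butyl(diphenyl)silyl]oxy}but-3-en-2-yl]oxy}methyl)pent-4-enoate | C=C[C@@H](CC(=O)OC(C)(C)C)CO[C@H](CO[Si](c1ccccc1)(c1ccccc1)C(C)(C)C)C=C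
F6 | step 5 | tert-butyl 2-((3R,6S)-6-{[tert-butyl(diphenyl)silyl]oxymethyl}-3,6-dihydro-2H-pyran-3-yl)acetate | CC(C)(C)[Si](c1ccccc1)(c1ccccc1)OC[C@@H]1C=C[C@@H](CC(=O)OC(C)(C)C)CO1
F7 | step 15 | 1-{(2S,5R)-5-[(3E,7E)-4,8,12-trimethyltrideca-3,7,11-trien-1-yl]oxan-2-yl}ethan-1-ol (carbinol epimers) | CC(O)[C@@H]1CC[C@@H](CC/C=C(\C)CC/C=C(\C)CCC=C(C)C)CO1
F8 | step 15 | 1-{(2S,5R)-5-[(3E,7E)-4,8,12-trimethyltrideca-3,7,11-trien-1-yl]oxan-2-yl}ethan-1-one | CC(=O)[C@@H]1CC[C@@H](CC/C=C(\C)CC/C=C(\C)CCC=C(C)C)CO1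
F9 | step 15 | 1-{(2S,5R)-5-[(3E,7E)-4,8,12-trimethyltrideca-3,7,11-trien-1-yl]oxan-2-yl}ethenyl trifluoromethanesulfonate | C=C(OS(=O)(=O)C(F)(F)F)[C@@H]1CC[C@@H](CC/C=C(\C)CC/C=C(\C)CCC=C(C)C)CO1
F10 | step 3 | (2E)-but-2-ene-1,4-diol | OC/C=C/CO
F11 | step 3 | (2E)-4-{[tert-butyl(diphenyl)silyl]oxy}but-2-en-1-ol | OC/C=C/CO[Si](c1ccccc1)(c1ccccc1)C(C)(C)C
F12 | step 3 | tert-butyl (2E)-4-{[tert-butyl(diphenyl)silyl]oxy}but-2-en-1-yl carbonate | CC(C)(C)OC(=O)OC/C=C/CO[Si](c1ccccc1)(c1ccccc1)C(C)(C)C
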